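In a one-step world, E + J → L runs at k[E][J] and [L] climbs for as long as E and J are both present. We test that picture on the flasks below, closed and stirred at one temperature.

| flask | E | J | time |
|---|---|---|---|
| green | 0.600 M | 0.720 M |  |
| ochre | 0.240 M | 0.360 M |  |
| red | 0.900 M | 0.720 M |  |
| violet | 0.200 M | 1.40 M | 4.0 min |

- green run (time / min: [L] / M): 0.30: 0.0631; 0.92: 0.1569; 1.8: 0.2424; 2.8: 0.2888; 4.0: 0.3176
- ochre run (time / min: [L] / M): 0.30: 0.0138; 0.92: 0.0385; 1.8: 0.0675; 2.8: 0.0856; 4.0: 0.1021
- red run (time / min: [L] / M): 0.30: 0.0861; 0.92: 0.2184; 1.8: 0.3199; 2.8: 0.3788; 4.0: 0.4127

(each reading ± 0.002 M)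

- Overall: E + J -> L.
- Constant volume, constant temperature.
- A reading of a species includes what of it is bound.
- "The second partner" is J.
- An order is taken over about fifteen percent of the charge, up and down.

* the exponent of [J] in the starting rate at the charge of the green run (at the point where two percent of the E have become L)
* the exponent of [E] in the starting rate at the charge of the green run (at the point where two percent of the E have become L) (one fixed amount of L, the same in the runs compared)
* L in the violet run at 4.0 min, as a share of the E charged

We reckon the violet share; the two orders get no figure of ours.

1. The fill is our name for the forward rate k[E][J]. Early on, the first green reading, with mid-interval concentrations, gives k = 0.537 L mol⁻¹ min⁻¹.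

2. The comparison. Between the last two green readings, [L] averages 0.303 M and rises at 0.0240 M min⁻¹. Counting [E] and [J] as charge minus [L], the one-step world predicts 0.0665 M min⁻¹, so the green run rises more slowly than its fill.

3. The drain. We name the missing rate per unit of [L] the drain of L, a first-order constant for losing L, and the green run reads 0.140 min⁻¹. With the same k, the red run reads 0.151 min⁻¹ and the ochre run 0.0762 min⁻¹; in ochre, [L] is lower, so the scatter weighs more there.

4. The violet flask. With E as limiting reagent and [J] taken as 1.30 M, the fill is pseudo-first-order with constant 0.699 min⁻¹, well above the drain.

5. Where the drain leads. If L returns to E + J, this is a two-state relaxation, and violet reaches 80.4% at 4.0 min. If L goes onward to something else, violet holds 63.8%. We do not split the drain between these two ends, so we commit to the middle, 72.1%.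

The forecast gave 0.95 in [J], 0.85 in [E] and 84% for violet (range 70% to 93%), on the ground that “L stays low, so conversion should be high”.

The simulation gives 0.86 in [J], 0.90 in [E], and 73.4% for violet, against our 72.1%.

    E + J ⇌ L (0.7920 L mol⁻¹ min⁻¹, 0.08340 min⁻¹)
    L → Yx (0.05442 min⁻¹)
    E + J ⇌ EJ, settled at all times (0.3580 L mol⁻¹)

The violet result lies 57.7% of the way from our onward end to our returning end; taken as a straight share, that is an estimate of 0.0808 min⁻¹ of the green drain as return and 0.0592 min⁻¹ as onward loss. The step from L to Yx costs the violet run 12 percentage points: without that step it stands at 84.9%, not 73.4%.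

The readings stem from a simulated flask with constants of no real substance.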